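1. At early times D runs ahead of Q: cedar shows D at 8.4% by 10.0 min, near its later 9.0%, while Q climbs from 6.8% to 18.3%.

| flask | L | G | remark | time |
|---|---|---|---|---|
| cedar | 0.50 M | 0.5 mol% | run made earlier |  |
| larch | 0.50 M | 0.75 mol% | run made earlier |  |
| elm | 0.75 M | 1 mol% | run made earlier |  |
| flask | 0.50 M | 1 mol% |  | 2.0 h |

| run | time / min | Q / % | D / % |
|---|---|---|---|
| cedar | 10.0 | 6.8 | 8.4 |
| cedar | 25.0 | 13.0 | 8.4 |
| cedar | 50.0 | 18.0 | 9.2 |
| cedar | 80.0 | 18.3 | 9.0 |
| larch | 10.0 | 8.0 | 9.6 |
| larch | 25.0 | 15.4 | 10.5 |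
| larch | 50.0 | 17.5 | 10.3 |
| larch | 80.0 | 18.0 | 10.2 |
| elm | 6.00 | 6.2 | 10.1 |
| elm | 12.0 | 9.5 | 11.0 |
| elm | 30.0 | 15.8 | 13.8 |
| elm | 80.0 | 16.4 | 18.9 |

(each reading ± 0.5 percentage points)

* ratio of Q to D at 15 s
* ratio of Q to D at 5.0 min
* ratio of Q to D at 2.0 h
* which of Q and D there is more of at 2.0 h

- what is said of D includes X
- X is a solid; its amount is given per volume of the solution
- the numbers in the tables scatter by 0.5 percentage points (one standard deviation)
- steps under discussion: L + G <-> D + G; D <-> Q; Q <-> L; X <-> D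

2. The quantity to carry is w, the ratio c_Q/c_L in the last sample of a run, with L taken as what the charge leaves after Q and D. It is a reading of the equilibrium constant between L and Q. Cedar gives 0.252, larch 0.251 and elm 0.253, so the mean reading of w is 0.252.

3. For this flask, the step in G from cedar to larch, taken once more, puts D at 11.4%. Starting from larch's Q, the balance leaves L 70.6%, so Q is 17.8%. Put back, that leaves L 70.8% and Q 17.8%. The late ratio is therefore 1.57, with Q ahead. In closed form, late in a run at this w, Q is 0.201 of what D leaves of the charge.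

4. D as reported counts X, so no solid is to be taken out of this flask before a reading. In elm, D gained 5.1 percentage points from 30.0 min to 80.0 min, more than Q's 0.6 points.

The forecast gives 0.08, 0.6 and 1.6, with Q ahead, a late ratio above this reckoning, on the ground that “Q/L ends near 0.25 in every run”.

The flask gives 0.0835, 0.466 and 1.64, with Q ahead; its D at 2.00 h includes X at 1.56%. With that flask's D of 11.2%, the carried rule gives Q 17.9%, and the flask stands at 18.3%.

    L + G ⇌ D + G, rate k1*[L]*[G] forward; the back reaction follows from the equilibrium constant (K = 0.137, k = 637 M⁻¹ h⁻¹)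
    D ⇌ Q (K = 1.90, k = 6.12 h⁻¹)
    Q ⇌ L (k = 0.819 h⁻¹)
    X ⇌ D, rate k4*(cs4 - [D]) while solid is left; crystals form when [D] > cs4 (solubility = 47.0 mM, k = 2.80 h⁻¹)

The neighbour flask, charged with 1.7 mol% of G, ends with D at 11.5%, for which the rule gives Q 17.8%. Computed, it holds Q 18.3% and a ratio of 1.59.

The numbers in the tables were generated by integration for an exercise.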